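## Retrosynthetic overview

1. The side chain is made last: sp3–sp2 Negishi coupling of a CH2CH2I arm on C-3 with (E)-2-iodobut-2-ene-1,4-diol bis-TBS ether, then desilylation.
2. The bridged γ-lactone comes from the C-8a tert-butyl ester adding to the C-7=C-8 bond of a cycloheptatriene (acid, Markovnikov); C-2 and C-3a are set afterwards by hydroxyl-directed hydrogenation.
3. The 5–7 core comes from an intramolecular Büchner reaction of an acyclic α-diazo-β-keto ester on a 2-chloro-5-methylphenyl ring: the carbenoid carbon expands the benzene ring (six carbons) to the cycloheptatriene (seven) while the cyclopentanone closes. Chlorine blocks one ortho carbon; the ketone is removed through its enol triflate.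
4. Enabling feature: six carbons of the seven-membered carbocycle map onto a toluene ring (C-3a = ipso carbon bonded to the cyclopentane quaternary C-3, C-8 = ortho CH, C-7 = methyl-bearing meta carbon). The seventh, the quaternary ring-fusion carbon C-8a, carries the lactone carbonyl, is also a cyclopentane atom, and sits between ipso and ortho carbon.
5. Precursor: Suzuki coupling on 4-bromofuranone, DIBAL-H, lipase acylation, enantioselective Ireland–Claisen (quaternary C-3), hydroboration/δ-lactone, acetate-enolate opening, diazo transfer. Ring order: arene (bought), then cyclopentanone and seven-membered ring together (step 10), then lactone (step 13).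

Key step: step 10

Assumption: the (4R,5R)-bromoborane controller is taken to give (2S,3R)-10 in step 5; if the sense of induction is the opposite, its (4S,5S)-enantiomer is used. The C-2 centre made there is erased in step 11 and reset in step 14, so only C-3 has to be delivered.

Remark: locants of bicyclic compounds follow azulene numbering (C-1, C-2, C-3 cyclopentane; C-3a and C-8a ring fusion; C-4 to C-8 seven-membered ring).

## Route

Step 1
Reactants: 1 4-bromofuran-2(5H)-one; 2 (2-chloro-5-methylphenyl)boronic acid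
Product: 3 4-(2-chloro-5-methylphenyl)furan-2(5H)-one
Conditions: Pd(PPh3)4 (3 mol %), K2CO3, toluene/H2O, 80 °C
Reagents that add atoms: none
Why: Suzuki–Miyaura coupling at the vinylogous acyl bromide, which adds to zerovalent palladium far faster than the aryl chloride, and the butenolide ring fixes the cis relationship of the two future allylic oxygens.

Step 2
Reactants: 3 4-(2-chloro-5-methylphenyl)furan-2(5H)-one
Product: 4 (Z)-2-(2-chloro-5-methylphenyl)but-2-ene-1,4-diol
Conditions: DIBAL-H (3.5 equiv), CH2Cl2, −78 to 0 °C; Rochelle salt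
Reagents that add atoms: none
Why: 1,2-reduction of the unsaturated lactone by DIBAL-H should give the diol with the Z geometry inherited from the ring.

Step 3
Reactants: 4 (Z)-2-(2-chloro-5-methylphenyl)but-2-ene-1,4-diol; 5 ethenyl propanoate
Product: 6 (Z)-3-(2-chloro-5-methylphenyl)-4-hydroxybut-2-en-1-yl propanoate
Conditions: immobilised lipase B from Candida antarctica, MTBE, 25 °C
Reagents that add atoms: none
Why: lipase-catalysed (serine hydrolase) regioselective transesterification should acylate the less hindered primary hydroxyl remote from the aryl-bearing carbon and is irreversible because the vinyl alcohol tautomerises.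

Step 4
Reactants: 6 (Z)-3-(2-chloro-5-methylphenyl)-4-hydroxybut-2-en-1-yl propanoate
Product: 7 (Z)-4-[(tert-butyldiphenylsilyl)oxy]-3-(2-chloro-5-methylphenyl)but-2-en-1-yl propanoate
Conditions: TBDPSCl, imidazole, DMF, 25 °C
Reagents that add atoms: tert-butyl(chloro)diphenylsilane CC(C)(C)[Si](Cl)(c1ccccc1)c1ccccc1
Why: standard silylation of the remaining primary allylic alcohol; the bulky TBDPS group later shields one face of the core and its own neighbouring C–H bonds from the carbenoid.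

Step 5
Reactants: 7 (Z)-4-[(tert-butyldiphenylsilyl)oxy]-3-(2-chloro-5-methylphenyl)but-2-en-1-yl propanoate
Product: 10 (2S,3R)-3-{[(tert-butyldiphenylsilyl)oxy]methyl}-3-(2-chloro-5-methylphenyl)-2-methylpent-4-enoic acid, via boron ketene acetal 8 (not isolated), via acyloxyborane 9 (not isolated)
Conditions: (4R,5R)-2-bromo-4,5-diphenyl-1,3-bis{[3,5-bis(trifluoromethyl)phenyl]sulfonyl}-1,3,2-diazaborolidine (1.2 equiv), Et3N, toluene/hexane, −78 to 4 °C; H2O work-up; chromatography
Reagents that add atoms: none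
Why: enantioselective ester-enolate (Ireland-type) Claisen rearrangement through a chiral boron ketene acetal, in which a chair transition state with the aryl group equatorial creates the quaternary C-3 (R) and C-2 (S) and the C2-symmetric diazaborolidine sets the absolute sense, as known for 3,3-disubstituted allyl propanoates.

Step 6
Reactants: 10 (2S,3R)-3-{[(tert-butyldiphenylsilyl)oxy]methyl}-3-(2-chloro-5-methylphenyl)-2-methylpent-4-enoic acid
Product: 13 (3S,4R)-4-{[(tert-butyldiphenylsilyl)oxy]methyl}-4-(2-chloro-5-methylphenyl)-3-methyloxan-2-one, via bis(9-BBN) adduct 11 (not isolated), via hydroxy acid 12 (not isolated)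
Conditions: 9-BBN (2.5 equiv), THF, 0 to 25 °C; NaOH, H2O2, 0 °C; HCl to pH 3, then TsOH (cat.), CH2Cl2, 25 °C
Reagents that add atoms: hydrogen peroxide OO
Why: anti-Markovnikov hydroboration of the vinyl group with 9-BBN (one equivalent is consumed by the acid), oxidation and acid-catalysed δ-lactonisation, helped by the quaternary centre, protect acid and new alcohol in one ring without touching the stereocentres.

Step 7
Reactants: 13 (3S,4R)-4-{[(tert-butyldiphenylsilyl)oxy]methyl}-4-(2-chloro-5-methylphenyl)-3-methyloxan-2-one; 14 tert-butyl acetate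
Product: 15 tert-butyl (4S,5R)-5-{[(tert-butyldiphenylsilyl)oxy]methyl}-5-(2-chloro-5-methylphenyl)-7-hydroxy-4-methyl-3-oxoheptanoate
Conditions: LDA (2.5 equiv), 14 (2.5 equiv), THF, −78 °C; then 13, −78 to −40 °C; NH4Cl
Reagents that add atoms: none
Why: Claisen-type acylation of lithio tert-butyl acetate by the lactone should give the β-keto ester and free the primary alkoxide, and the product rests as its enolate so that no second addition occurs.

Step 8
Reactants: 15 tert-butyl (4S,5R)-5-{[(tert-butyldiphenylsilyl)oxy]methyl}-5-(2-chloro-5-methylphenyl)-7-hydroxy-4-methyl-3-oxoheptanoate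
Product: 16 tert-butyl (4S,5R)-7-[(tert-butyldimethylsilyl)oxy]-5-{[(tert-butyldiphenylsilyl)oxy]methyl}-5-(2-chloro-5-methylphenyl)-4-methyl-3-oxoheptanoate
Conditions: TBSCl, imidazole, CH2Cl2, 0 to 25 °C
Reagents that add atoms: tert-butyl(chloro)dimethylsilane CC(C)(C)[Si](C)(C)Cl
Why: silylation of the primary alcohol (open-chain form of the hydroxy ketone) as an acid-labile TBS ether that is orthogonal to the TBDPS ether.

Step 9
Reactants: 16 tert-butyl (4S,5R)-7-[(tert-butyldimethylsilyl)oxy]-5-{[(tert-butyldiphenylsilyl)oxy]methyl}-5-(2-chloro-5-methylphenyl)-4-methyl-3-oxoheptanoate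
Product: 17 tert-butyl (4S,5R)-7-[(tert-butyldimethylsilyl)oxy]-5-{[(tert-butyldiphenylsilyl)oxy]methyl}-5-(2-chloro-5-methylphenyl)-2-diazo-4-methyl-3-oxoheptanoate
Conditions: 4-acetamidobenzenesulfonyl azide, Et3N, MeCN, 0 to 25 °C
Reagents that add atoms: 4-acetamidobenzenesulfonyl azide CC(=O)Nc1ccc(cc1)S(=O)(=O)N=[N+]=[N-]
Why: Regitz diazo transfer to the active methylene of the β-keto ester.

Step 10
Reactants: 17 tert-butyl (4S,5R)-7-[(tert-butyldimethylsilyl)oxy]-5-{[(tert-butyldiphenylsilyl)oxy]methyl}-5-(2-chloro-5-methylphenyl)-2-diazo-4-methyl-3-oxoheptanoate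
Product: 19 tert-butyl (2S,3R,8aS)-3-{2-[(tert-butyldimethylsilyl)oxy]ethyl}-3-{[(tert-butyldiphenylsilyl)oxy]methyl}-4-chloro-2,7-dimethyl-1-oxo-2,3-dihydroazulene-8a(1H)-carboxylate, via norcaradiene 18 (not isolated)
Conditions: Rh2(OAc)4 (2 mol %), CH2Cl2 (high dilution, slow addition of 17), 40 °C
Reagents that add atoms: none
Why: Rh2(OAc)4 turns the diazo ester into an electrophilic acceptor/acceptor rhodium carbenoid, which cyclopropanates the ipso/ortho bond of the arene to norcaradiene 18, and disrotatory 6π opening of the former ipso–ortho bond then inserts the carbenoid carbon into the benzene ring (six to seven carbons) to give cycloheptatriene 19. The closest known reaction type is the intramolecular Büchner reaction of 2-diazo-3-oxo-5-arylpentanoates to 1-oxo-dihydroazulene-8a-carboxylates, known in racemic and catalyst-controlled enantioselective form. The cyclopentanone is closed by bond formation between the carbenoid carbon and the ipso carbon (five-membered, exo to the arene bond that is attacked), whereas the seven-membered ring is not closed but arises by electrocyclic one-carbon expansion of the arene. The new quaternary stereocentre C-8a is controlled by the neighbouring quaternary C-3: the arene rotamer that puts the ortho chlorine next to the slim CH2CH2OTBS arm and away from CH2OTBDPS should be attacked, which places the ester cis to that arm, and the C-2 methyl on the opposite face supports this. The step needs regioselectivity between the two ortho carbons, secured by the chlorine that blocks the ortho carbon para to the methyl group so that the methyl ends up at C-7, and chemoselectivity over 1,5-C–H insertion, secured by the steric shielding of the CH2OTBDPS hydrogens and the inductive deactivation of the CH2 next to CH2OTBS.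

Step 11
Reactants: 19 tert-butyl (2S,3R,8aS)-3-{2-[(tert-butyldimethylsilyl)oxy]ethyl}-3-{[(tert-butyldiphenylsilyl)oxy]methyl}-4-chloro-2,7-dimethyl-1-oxo-2,3-dihydroazulene-8a(1H)-carboxylate
Product: 20 tert-butyl (3R,8aS)-3-{2-[(tert-butyldimethylsilyl)oxy]ethyl}-3-{[(tert-butyldiphenylsilyl)oxy]methyl}-4-chloro-2,7-dimethyl-1-{[(trifluoromethyl)sulfonyl]oxy}azulene-8a(3H)-carboxylate
Conditions: KHMDS (1.2 equiv), THF, −78 °C; then PhNTf2, −78 to 0 °C; NH4Cl
Reagents that add atoms: N-phenylbis(trifluoromethanesulfonimide) O=S(=O)(N(c1ccccc1)S(=O)(=O)C(F)(F)F)C(F)(F)F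
Why: kinetic deprotonation at C-2, the only enolisable position, and O-triflation turn the activating ketone into an alkenyl triflate, which erases the C-2 stereocentre (reset in step 14) and removes the carbonyl that would assist acid-promoted re-aromatisation.

Step 12
Reactants: 20 tert-butyl (3R,8aS)-3-{2-[(tert-butyldimethylsilyl)oxy]ethyl}-3-{[(tert-butyldiphenylsilyl)oxy]methyl}-4-chloro-2,7-dimethyl-1-{[(trifluoromethyl)sulfonyl]oxy}azulene-8a(3H)-carboxylate
Product: 21 tert-butyl (3R,8aR)-3-{2-[(tert-butyldimethylsilyl)oxy]ethyl}-3-{[(tert-butyldiphenylsilyl)oxy]methyl}-2,7-dimethylazulene-8a(3H)-carboxylate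
Conditions: Pd(OAc)2 (10 mol %), XPhos (20 mol %), HCO2H, Et3N, DMF, 80 °C
Reagents that add atoms: none
Why: palladium-catalysed formate reduction (oxidative addition to zerovalent palladium, formate decarboxylation, C–H reductive elimination) should replace both the triflate of the former ketone and the blocking chlorine by hydrogen before any allylic ester is present in the molecule.

Step 13
Reactants: 21 tert-butyl (3R,8aR)-3-{2-[(tert-butyldimethylsilyl)oxy]ethyl}-3-{[(tert-butyldiphenylsilyl)oxy]methyl}-2,7-dimethylazulene-8a(3H)-carboxylate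
Product: 23 (3R,7R,8aR)-3-{[(tert-butyldiphenylsilyl)oxy]methyl}-7-hydroxy-3-(2-hydroxyethyl)-2,7-dimethyl-3,7,8,8a-tetrahydroazulene-8a-carboxylic acid 8a,7-lactone, via TBS-protected lactone 22 (not isolated)
Conditions: TFA/CH2Cl2 (1:5), −20 to 0 °C; then THF/H2O, 25 °C
Reagents that add atoms: none
Why: Brønsted-acid lactonisation, in which protonation of the triene at its open terminus C-8 gives a pentadienyl cation with a tertiary end at the methyl-bearing C-7 that the C-8a ester carbonyl captures in a five-membered ring with loss of isobutene, so that the C-7 configuration is dictated by the bridge, after which aqueous acid cleaves the primary TBS ether.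

Step 14
Reactants: 23 (3R,7R,8aR)-3-{[(tert-butyldiphenylsilyl)oxy]methyl}-7-hydroxy-3-(2-hydroxyethyl)-2,7-dimethyl-3,7,8,8a-tetrahydroazulene-8a-carboxylic acid 8a,7-lactone
Product: 24 (2R,3R,3aR,7S,8aS)-3-{[(tert-butyldiphenylsilyl)oxy]methyl}-7-hydroxy-3-(2-hydroxyethyl)-2,7-dimethyldecahydroazulene-8a-carboxylic acid 8a,7-lactone
Conditions: [Ir(cod)(PCy3)(py)]PF6 (10 mol %), H2 (50 bar), CH2Cl2, 25 °C
Reagents that add atoms: none
Why: hydroxyl-directed homogeneous hydrogenation (Crabtree type), in which the CH2CH2OH arm on C-3 and the lactone carbonyl lie on the same face and bind iridium, so that H2 should be delivered to C-1=C-2 and C-3a=C-4 from that face, setting C-2 (methyl cis to CH2OTBDPS) and the cis ring fusion at C-3a while the CH2OTBDPS group blocks the other face.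

Step 15
Reactants: 24 (2R,3R,3aR,7S,8aS)-3-{[(tert-butyldiphenylsilyl)oxy]methyl}-7-hydroxy-3-(2-hydroxyethyl)-2,7-dimethyldecahydroazulene-8a-carboxylic acid 8a,7-lactone
Product: 25 (2R,3R,3aR,7S,8aS)-3-{[(tert-butyldiphenylsilyl)oxy]methyl}-7-hydroxy-3-(2-iodoethyl)-2,7-dimethyldecahydroazulene-8a-carboxylic acid 8a,7-lactone
Conditions: I2, PPh3, imidazole, CH2Cl2, 0 to 25 °C
Reagents that add atoms: iodine [I][I]
Why: Appel-type iodination (SN2 at the unhindered primary carbon) leaves the lactone and the neopentyl silyl ether untouched.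

Step 16
Reactants: 26 but-2-yne-1,4-diol
Product: 28 (E)-2-iodobut-2-ene-1,4-diol, via alkenylstannane 27 (not isolated)
Conditions: Bu3SnH, PdCl2(PPh3)2 (1 mol %), THF, 25 °C; then I2, CH2Cl2, 0 °C
Reagents that add atoms: iodine [I][I]
Why: palladium-catalysed syn-hydrostannation of the symmetrical alkyne followed by iododestannylation with retention gives the alkenyl iodide in which the two hydroxymethyl groups are cis.

Step 17
Reactants: 28 (E)-2-iodobut-2-ene-1,4-diol
Product: 29 (E)-1,4-bis[(tert-butyldimethylsilyl)oxy]-2-iodobut-2-ene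
Conditions: TBSCl (2.4 equiv), imidazole, DMF, 25 °C
Reagents that add atoms: tert-butyl(chloro)dimethylsilane CC(C)(C)[Si](C)(C)Cl
Why: standard double silylation of the primary allylic alcohols.

Step 18
Reactants: 25 (2R,3R,3aR,7S,8aS)-3-{[(tert-butyldiphenylsilyl)oxy]methyl}-7-hydroxy-3-(2-iodoethyl)-2,7-dimethyldecahydroazulene-8a-carboxylic acid 8a,7-lactone; 29 (E)-1,4-bis[(tert-butyldimethylsilyl)oxy]-2-iodobut-2-ene
Product: 31 (2R,3R,3aR,7S,8aS)-3-{(3Z)-5-[(tert-butyldimethylsilyl)oxy]-3-{[(tert-butyldimethylsilyl)oxy]methyl}pent-3-en-1-yl}-3-{[(tert-butyldiphenylsilyl)oxy]methyl}-7-hydroxy-2,7-dimethyldecahydroazulene-8a-carboxylic acid 8a,7-lactone, via alkylzinc iodide 30 (not isolated)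
Conditions: Zn dust, LiCl, THF, 40 °C; then 29, Pd(OAc)2 (5 mol %), SPhos (10 mol %), 25 to 50 °C
Reagents that add atoms: none
Why: zinc insertion into the primary iodide and Negishi sp3–sp2 coupling with retention of the alkenyl iodide geometry should give the Z-trisubstituted alkene, and the organozinc tolerates lactone and silyl ethers.

Step 19
Reactants: 31 (2R,3R,3aR,7S,8aS)-3-{(3Z)-5-[(tert-butyldimethylsilyl)oxy]-3-{[(tert-butyldimethylsilyl)oxy]methyl}pent-3-en-1-yl}-3-{[(tert-butyldiphenylsilyl)oxy]methyl}-7-hydroxy-2,7-dimethyldecahydroazulene-8a-carboxylic acid 8a,7-lactone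
Product: 32 (2R,3R,3aR,7S,8aS)-7-hydroxy-3-(hydroxymethyl)-3-[(3Z)-5-hydroxy-3-(hydroxymethyl)pent-3-en-1-yl]-2,7-dimethyldecahydroazulene-8a-carboxylic acid 8a,7-lactone (CNP0216031.1)
Conditions: TBAF, AcOH, THF, 0 to 25 °C
Reagents that add atoms: none
Why: acetic-acid-buffered fluoride desilylation should free the three primary alcohols without opening the lactone or touching the allylic diol.

## Compound list

1 | 4-bromofuran-2(5H)-one | O=C1OCC(Br)=C1 | starting material
2 | (2-chloro-5-methylphenyl)boronic acid | Cc1ccc(Cl)c(B(O)O)c1 | starting material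
3 | 4-(2-chloro-5-methylphenyl)furan-2(5H)-one | O=C1OCC(=C1)c1cc(C)ccc1Cl | intermediate
4 | (Z)-2-(2-chloro-5-methylphenyl)but-2-ene-1,4-diol | OC/C=C(\CO)c1cc(C)ccc1Cl | intermediate
5 | ethenyl propanoate | CCC(=O)OC=C | starting material
6 | (Z)-3-(2-chloro-5-methylphenyl)-4-hydroxybut-2-en-1-yl propanoate | CCC(=O)OC/C=C(\CO)c1cc(C)ccc1Cl | intermediate
7 | (Z)-4-[(tert-butyldiphenylsilyl)oxy]-3-(2-chloro-5-methylphenyl)but-2-en-1-yl propanoate | CCC(=O)OC/C=C(\CO[Si](c1ccccc1)(c1ccccc1)C(C)(C)C)c1cc(C)ccc1Cl | intermediate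
8 | boron ketene acetal of 7 (methyl cis to the allyloxy oxygen; boron bears the (4R,5R)-diazaborolidine) | C/C=C(\OC/C=C(\CO[Si](c1ccccc1)(c1ccccc1)C(C)(C)C)c1cc(C)ccc1Cl)/OB1N(S(=O)(=O)c2cc(cc(c2)C(F)(F)F)C(F)(F)F)[C@H](c2ccccc2)[C@@H](c2ccccc2)N1S(=O)(=O)c1cc(cc(c1)C(F)(F)F)C(F)(F)F | intermediate
9 | acyloxyborane of acid 10 with the (4R,5R)-diazaborolidine | C[C@H](C(=O)OB1N(S(=O)(=O)c2cc(cc(c2)C(F)(F)F)C(F)(F)F)[C@H](c2ccccc2)[C@@H](c2ccccc2)N1S(=O)(=O)c1cc(cc(c1)C(F)(F)F)C(F)(F)F)[C@](c1cc(C)ccc1Cl)(CO[Si](c1ccccc1)(c1ccccc1)C(C)(C)C)C=C | intermediate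
10 | (2S,3R)-3-{[(tert-butyldiphenylsilyl)oxy]methyl}-3-(2-chloro-5-methylphenyl)-2-methylpent-4-enoic acid | C[C@H](C(=O)O)[C@](c1cc(C)ccc1Cl)(CO[Si](c1ccccc1)(c1ccccc1)C(C)(C)C)C=C | intermediate
11 | bis(9-BBN) adduct of 10 (acyloxyborane at the carboxyl group; B-alkyl-9-BBN at the terminal carbon) | C[C@H](C(=O)OB1C2CCCC1CCC2)[C@](c1cc(C)ccc1Cl)(CO[Si](c1ccccc1)(c1ccccc1)C(C)(C)C)CCB1C2CCCC1CCC2 | intermediate
12 | (2S,3R)-3-{[(tert-butyldiphenylsilyl)oxy]methyl}-3-(2-chloro-5-methylphenyl)-5-hydroxy-2-methylpentanoic acid | C[C@H](C(=O)O)[C@](c1cc(C)ccc1Cl)(CO[Si](c1ccccc1)(c1ccccc1)C(C)(C)C)CCO | intermediate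
13 | (3S,4R)-4-{[(tert-butyldiphenylsilyl)oxy]methyl}-4-(2-chloro-5-methylphenyl)-3-methyloxan-2-one | C[C@@H]1C(=O)OCC[C@@]1(c1cc(C)ccc1Cl)CO[Si](c1ccccc1)(c1ccccc1)C(C)(C)C | intermediate
14 | tert-butyl acetate | CC(=O)OC(C)(C)C | starting material
15 | tert-butyl (4S,5R)-5-{[(tert-butyldiphenylsilyl)oxy]methyl}-5-(2-chloro-5-methylphenyl)-7-hydroxy-4-methyl-3-oxoheptanoate | C[C@H](C(=O)CC(=O)OC(C)(C)C)[C@](c1cc(C)ccc1Cl)(CO[Si](c1ccccc1)(c1ccccc1)C(C)(C)C)CCO | intermediate
16 | tert-butyl (4S,5R)-7-[(tert-butyldimethylsilyl)oxy]-5-{[(tert-butyldiphenylsilyl)oxy]methyl}-5-(2-chloro-5-methylphenyl)-4-methyl-3-oxoheptanoate | C[C@H](C(=O)CC(=O)OC(C)(C)C)[C@](c1cc(C)ccc1Cl)(CO[Si](c1ccccc1)(c1ccccc1)C(C)(C)C)CCO[Si](C)(C)C(C)(C)C | intermediate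
17 | tert-butyl (4S,5R)-7-[(tert-butyldimethylsilyl)oxy]-5-{[(tert-butyldiphenylsilyl)oxy]methyl}-5-(2-chloro-5-methylphenyl)-2-diazo-4-methyl-3-oxoheptanoate | C[C@H](C(=O)C(=[N+]=[N-])C(=O)OC(C)(C)C)[C@](c1cc(C)ccc1Cl)(CO[Si](c1ccccc1)(c1ccccc1)C(C)(C)C)CCO[Si](C)(C)C(C)(C)C | intermediate
18 | norcaradiene valence tautomer of 19 (cyclopropane from the carbenoid carbon, the arene ipso carbon and the ortho CH) | C[C@@H]1C(=O)[C@]2(C(=O)OC(C)(C)C)[C@H]3C(C)=CC=C(Cl)[C@@]23[C@@]1(CO[Si](c1ccccc1)(c1ccccc1)C(C)(C)C)CCO[Si](C)(C)C(C)(C)C | intermediate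
19 | tert-butyl (2S,3R,8aS)-3-{2-[(tert-butyldimethylsilyl)oxy]ethyl}-3-{[(tert-butyldiphenylsilyl)oxy]methyl}-4-chloro-2,7-dimethyl-1-oxo-2,3-dihydroazulene-8a(1H)-carboxylate | C[C@@H]1C(=O)[C@]2(C(=O)OC(C)(C)C)C=C(C)C=CC(Cl)=C2[C@@]1(CO[Si](c1ccccc1)(c1ccccc1)C(C)(C)C)CCO[Si](C)(C)C(C)(C)C | intermediate
20 | tert-butyl (3R,8aS)-3-{2-[(tert-butyldimethylsilyl)oxy]ethyl}-3-{[(tert-butyldiphenylsilyl)oxy]methyl}-4-chloro-2,7-dimethyl-1-{[(trifluoromethyl)sulfonyl]oxy}azulene-8a(3H)-carboxylate | CC1=C(OS(=O)(=O)C(F)(F)F)[C@]2(C(=O)OC(C)(C)C)C=C(C)C=CC(Cl)=C2[C@@]1(CO[Si](c1ccccc1)(c1ccccc1)C(C)(C)C)CCO[Si](C)(C)C(C)(C)C | intermediate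
21 | tert-butyl (3R,8aR)-3-{2-[(tert-butyldimethylsilyl)oxy]ethyl}-3-{[(tert-butyldiphenylsilyl)oxy]methyl}-2,7-dimethylazulene-8a(3H)-carboxylate | CC1=C[C@]2(C(=O)OC(C)(C)C)C=C(C)C=CC=C2[C@@]1(CO[Si](c1ccccc1)(c1ccccc1)C(C)(C)C)CCO[Si](C)(C)C(C)(C)C | intermediate
22 | TBS ether of 23 at the 2-hydroxyethyl group (lactone closed) | CC1=C[C@]23C[C@](C)(C=CC=C2[C@@]1(CO[Si](c1ccccc1)(c1ccccc1)C(C)(C)C)CCO[Si](C)(C)C(C)(C)C)OC3=O | intermediate
23 | (3R,7R,8aR)-3-{[(tert-butyldiphenylsilyl)oxy]methyl}-7-hydroxy-3-(2-hydroxyethyl)-2,7-dimethyl-3,7,8,8a-tetrahydroazulene-8a-carboxylic acid 8a,7-lactone | CC1=C[C@]23C[C@](C)(C=CC=C2[C@@]1(CO[Si](c1ccccc1)(c1ccccc1)C(C)(C)C)CCO)OC3=O | intermediate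
24 | (2R,3R,3aR,7S,8aS)-3-{[(tert-butyldiphenylsilyl)oxy]methyl}-7-hydroxy-3-(2-hydroxyethyl)-2,7-dimethyldecahydroazulene-8a-carboxylic acid 8a,7-lactone | C[C@@H]1C[C@]23C[C@](C)(CCC[C@@H]2[C@@]1(CO[Si](c1ccccc1)(c1ccccc1)C(C)(C)C)CCO)OC3=O | intermediate
25 | (2R,3R,3aR,7S,8aS)-3-{[(tert-butyldiphenylsilyl)oxy]methyl}-7-hydroxy-3-(2-iodoethyl)-2,7-dimethyldecahydroazulene-8a-carboxylic acid 8a,7-lactone | C[C@@H]1C[C@]23C[C@](C)(CCC[C@@H]2[C@@]1(CO[Si](c1ccccc1)(c1ccccc1)C(C)(C)C)CCI)OC3=O | intermediate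
26 | but-2-yne-1,4-diol | OCC#CCO | starting material
27 | (E)-2-(tributylstannyl)but-2-ene-1,4-diol | OC/C=C(/[Sn](CCCC)(CCCC)CCCC)CO | intermediate
28 | (E)-2-iodobut-2-ene-1,4-diol | OC/C=C(/I)CO | intermediate
29 | (E)-1,4-bis[(tert-butyldimethylsilyl)oxy]-2-iodobut-2-ene | CC(C)(C)[Si](C)(C)OC/C=C(/I)CO[Si](C)(C)C(C)(C)C | intermediate
30 | alkylzinc iodide derived from 25 | C[C@@H]1C[C@]23C[C@](C)(CCC[C@@H]2[C@@]1(CO[Si](c1ccccc1)(c1ccccc1)C(C)(C)C)CC[Zn]I)OC3=O | intermediate
31 | (2R,3R,3aR,7S,8aS)-3-{(3Z)-5-[(tert-butyldimethylsilyl)oxy]-3-{[(tert-butyldimethylsilyl)oxy]methyl}pent-3-en-1-yl}-3-{[(tert-butyldiphenylsilyl)oxy]methyl}-7-hydroxy-2,7-dimethyldecahydroazulene-8a-carboxylic acid 8a,7-lactone | C[C@@H]1C[C@]23C[C@](C)(CCC[C@@H]2[C@@]1(CO[Si](c1ccccc1)(c1ccccc1)C(C)(C)C)CC/C(=C/CO[Si](C)(C)C(C)(C)C)CO[Si](C)(C)C(C)(C)C)OC3=O | intermediate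
32 | (2R,3R,3aR,7S,8aS)-7-hydroxy-3-(hydroxymethyl)-3-[(3Z)-5-hydroxy-3-(hydroxymethyl)pent-3-en-1-yl]-2,7-dimethyldecahydroazulene-8a-carboxylic acid 8a,7-lactone (CNP0216031.1) | C[C@@H]1C[C@]23C[C@](C)(CCC[C@@H]2[C@@]1(CO)CC/C(=C/CO)CO)OC3=O | target

## Step count and risks

Total step count: 19. Longest linear sequence: 17 (steps 1–15, 18, 19); steps 16 and 17 make the side-chain fragment.

Steps most likely to fail:

Step 10. The carbenoid may be diverted into 1,5-C–H insertion next to the silyl ethers, the cyclopropanation may occur on the wrong arene face, or the adduct may ring-contract back to an arene. Fallback: the ester is replaced by a nitrile, the acceptor for which intramolecular arene cyclopropanation is known to outrun C–H insertion. The fallback sets out from lactone 13 and comes back to the route at 23. Lactone 13 is opened with lithioacetonitrile (MeCN, LDA, THF, −78 °C) to (4S,5R)-5-{[(tert-butyldiphenylsilyl)oxy]methyl}-5-(2-chloro-5-methylphenyl)-7-hydroxy-4-methyl-3-oxoheptanenitrile F1, which is silylated (TBSCl, imidazole) to its TBS ether F2. Diazo transfer (4-acetamidobenzenesulfonyl azide, Et3N) gives the 2-diazo-3-oxonitrile F3, and Rh2(esp)2 in CH2Cl2 should give the norcaradiene nitrile F4, the valence tautomer of the cycloheptatriene. KHMDS/PhNTf2 gives the C-1 alkenyl triflate F5, and Pd(OAc)2/XPhos/HCO2H/Et3N removes triflate and chlorine to give the 8a-cyano tetraene F6. Hydration with [PtH(PMe2OH)(PMe2O)2H] in EtOH/H2O gives the 8a-carboxamide F7. TFA/CH2Cl2 followed by water then closes the lactone through the amide oxygen (iminolactone, hydrolysed with loss of ammonia) and cleaves the TBS ether, which gives 23.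

Step 13. Under Brønsted acid the cyclopentene double bond may be protonated in competition with the triene, the pentadienyl cation may undergo 1,2-shifts, or lactone closure may occur at the wrong cation terminus. Fallback: lactonisation by hydrogen-atom transfer under neutral conditions, setting out from 21 and coming back at 22. The tert-butyl ester is cleaved with TMSOTf/2,6-lutidine to the 8a-carboxylic acid F8. Cobalt-catalysed radical-polar crossover hydrolactonisation (Co(salen), N-fluoro-2,4,6-trimethylpyridinium triflate, PhSiH3, CH2Cl2) should deliver a hydrogen atom to the triene terminus C-8 and the carboxylate to C-7 after oxidation of the pentadienyl radical, giving 22. HF·pyridine then gives 23.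

Step 14. The alkene at C-3a, flanked by two quaternary carbons, may not be reduced, or hydrogen may be delivered from the face of the CH2OTBDPS group and give the trans ring fusion or the wrong C-2 epimer. Fallback: radical hydrogenation by hydrogen-atom transfer (Mn(dpm)3, PhSiH3, tert-butyl hydroperoxide, isopropanol, 25 °C), setting out from 23 and coming back at 24. This does not depend on metal coordination to a hindered alkene, and the tertiary radicals at C-3a and C-2 should take up hydrogen from the face opposite to the CH2OTBDPS group. This path contains no new compound, F0.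

Further compounds
F1 | step 10 | (4S,5R)-5-{[(tert-butyldiphenylsilyl)oxy]methyl}-5-(2-chloro-5-methylphenyl)-7-hydroxy-4-methyl-3-oxoheptanenitrile | C[C@H](C(=O)CC#N)[C@](c1cc(C)ccc1Cl)(CO[Si](c1ccccc1)(c1ccccc1)C(C)(C)C)CCO
F2 | step 10 | (4S,5R)-7-[(tert-butyldimethylsilyl)oxy]-5-{[(tert-butyldiphenylsilyl)oxy]methyl}-5-(2-chloro-5-methylphenyl)-4-methyl-3-oxoheptanenitrile | C[C@H](C(=O)CC#N)[C@](c1cc(C)ccc1Cl)(CO[Si](c1ccccc1)(c1ccccc1)C(C)(C)C)CCO[Si](C)(C)C(C)(C)C
F3 | step 10 | (4S,5R)-7-[(tert-butyldimethylsilyl)oxy]-5-{[(tert-butyldiphenylsilyl)oxy]methyl}-5-(2-chloro-5-methylphenyl)-2-diazo-4-methyl-3-oxoheptanenitrile | C[C@H](C(=O)C(=[N+]=[N-])C#N)[C@](c1cc(C)ccc1Cl)(CO[Si](c1ccccc1)(c1ccccc1)C(C)(C)C)CCO[Si](C)(C)C(C)(C)C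
F4 | step 10 | norcaradiene nitrile (8a-cyano analogue of 18) | C[C@@H]1C(=O)[C@]2(C#N)[C@H]3C(C)=CC=C(Cl)[C@@]23[C@@]1(CO[Si](c1ccccc1)(c1ccccc1)C(C)(C)C)CCO[Si](C)(C)C(C)(C)C
F5 | step 10 | 8a-cyano analogue of alkenyl triflate 20 (cycloheptatriene form) | CC1=C(OS(=O)(=O)C(F)(F)F)[C@]2(C#N)C=C(C)C=CC(Cl)=C2[C@@]1(CO[Si](c1ccccc1)(c1ccccc1)C(C)(C)C)CCO[Si](C)(C)C(C)(C)C
F6 | step 10 | 8a-cyano analogue of tetraene 21 | CC1=C[C@]2(C#N)C=C(C)C=CC=C2[C@@]1(CO[Si](c1ccccc1)(c1ccccc1)C(C)(C)C)CCO[Si](C)(C)C(C)(C)C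
F7 | step 10 | 8a-carboxamide analogue of tetraene 21 | CC1=C[C@]2(C(N)=O)C=C(C)C=CC=C2[C@@]1(CO[Si](c1ccccc1)(c1ccccc1)C(C)(C)C)CCO[Si](C)(C)C(C)(C)C
F8 | step 13 | 8a-carboxylic acid derived from tetraene 21 | CC1=C[C@]2(C(O)=O)C=C(C)C=CC=C2[C@@]1(CO[Si](c1ccccc1)(c1ccccc1)C(C)(C)C)CCO[Si](C)(C)C(C)(C)C
F0 | step 14 | none | none
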